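**Plan**

- Numbering is that of the eudesmanes: ring A = C1–C5 and C10; ring B = C5–C10; C14 is the methyl on C10, C15 the methyl on C4, and C11–C13 the acrylate. The retrosynthesis first takes the C11=C13 methylene back to a C11 phosphonate, then cuts ring A at C1–C2 and C3–C4. This excises C2–C3 as vinyl isobutyrate and leaves a ring B piece with a neopentyl iodide at C1 and an exocyclic allene C5=C4=C15H2.
- Enabling feature: the tetrasubstituted C4=C5 olefin with its C15 methyl, next to quaternary C10, is the hydrogen-quenched form of the allyl radical that forms when a C3 radical attacks the central allene carbon C4. C1 is a CH2 on quaternary C10, so its radical has no ring closure of its own and must add outward.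
- Forward: ring B comes from (R)-4-silyloxycyclohexenone. Two α'-alkylations build C10, a tethered phosphonoacetate Michael addition closes a temporary cis-γ-lactone (C7–C11), and the C5 ketone becomes the allene. The lactone is then opened to the C8 acetate and C12 methyl ester, the radical annulation closes ring A, and olefination with formaldehyde releases the acrylate.
- Stereochemistry: C8 is bought; C10 comes from attack anti to the C8 silyloxy group; C7 from the oxygen tether (cis to C8–O); C3 from the ring closure (pseudo-equatorial ester, cis to C14).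

Key step: step 11

Remark: enantiopure (R)-4-(tert-butyldimethylsilyloxy)cyclohex-2-en-1-one (1) is taken to be a purchasable building block.

**Step 1**
Reactants: 1 (R)-4-(tert-butyldimethylsilyloxy)cyclohex-2-en-1-one
Product: 2 (4R,6R)-4-(tert-butyldimethylsilyloxy)-6-methylcyclohex-2-en-1-one
Conditions: LiN(iPr)2 (LDA), THF, −78 °C; MeI, −78 → −30 °C
Reagents that add atoms: iodomethane, CI
Why: Kinetic α'-deprotonation of the enone gives the cross-conjugated lithium dienolate, which is methylated (enolate alkylation) mainly trans to the silyloxy group; this centre is re-enolised in step 2, so its configuration is of no consequence.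

**Step 2**
Reactants: 2 (4R,6R)-4-(tert-butyldimethylsilyloxy)-6-methylcyclohex-2-en-1-one
Product: 3 (4R,6S)-4-(tert-butyldimethylsilyloxy)-6-(hydroxymethyl)-6-methylcyclohex-2-en-1-one
Conditions: LiN(iPr)2 (LDA), THF, −78 °C; CH2O (gas, from cracked (CH2O)n), −78 → −40 °C; aq. NH4Cl
Reagents that add atoms: formaldehyde, C=O
Why: Aldol addition of the trisubstituted α'-enolate to monomeric formaldehyde creates quaternary C10; the electrophile should enter axially on the face anti to the C8 silyloxy group (half-chair with OSi pseudo-equatorial), so that CH2OH (the future C1) is trans and the methyl (C14) cis to the C8 oxygen.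

**Step 3**
Reactants: 3 (4R,6S)-4-(tert-butyldimethylsilyloxy)-6-(hydroxymethyl)-6-methylcyclohex-2-en-1-one
Product: 4 (4R,6R)-4-(tert-butyldimethylsilyloxy)-6-(iodomethyl)-6-methylcyclohex-2-en-1-one
Conditions: PPh3, I2, imidazole, PhMe, 80 °C
Reagents that add atoms: iodine, II
Why: Appel-type iodination of the primary neopentyl alcohol, in which iodide displaces the alkoxyphosphonium on heating and no stereocentre is touched.

**Step 4**
Reactants: 4 (4R,6R)-4-(tert-butyldimethylsilyloxy)-6-(iodomethyl)-6-methylcyclohex-2-en-1-one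
Product: 5 (4R,6R)-4-hydroxy-6-(iodomethyl)-6-methylcyclohex-2-en-1-one
Conditions: HF (48% aq.), MeCN, 0 °C → rt
Reagents that add atoms: none
Why: Acidic fluoride desilylation should spare the β-iodo ketone, and the γ-hydroxy enone cannot aromatise because C10 is quaternary.

**Step 5**
Reactants: 5 (4R,6R)-4-hydroxy-6-(iodomethyl)-6-methylcyclohex-2-en-1-one
Product: 6 (1R,5R)-5-(iodomethyl)-5-methyl-4-oxocyclohex-2-en-1-yl (diethoxyphosphoryl)acetate
Conditions: (EtO)2P(O)CH2CO2H, DCC, DMAP (cat.), CH2Cl2, 0 °C → rt
Reagents that add atoms: (diethoxyphosphoryl)acetic acid, CCOP(=O)(CC(=O)O)OCC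
Why: Steglich esterification of the secondary allylic alcohol hangs the C11–C12 nucleophile on the C8 oxygen.

**Step 6**
Reactants: 6 (1R,5R)-5-(iodomethyl)-5-methyl-4-oxocyclohex-2-en-1-yl (diethoxyphosphoryl)acetate
Product: 7 diethyl [(3aS,6R,7aR)-6-(iodomethyl)-6-methyl-2,5-dioxooctahydro-1-benzofuran-3-yl]phosphonate (cis-fused lactone; mixture of epimers at the phosphonate carbon)
Conditions: LiCl, DBU (0.2 equiv), MeCN, rt
Reagents that add atoms: none
Why: Intramolecular Michael addition of the softly enolised phosphonoacetate to the enone β-carbon closes the γ-lactone 5-exo-trig, and the short tether can deliver C11 to C7 only on the face of the C8 oxygen, which sets the cis C7/C8 relationship.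

**Step 7**
Reactants: 7 diethyl [(3aS,6R,7aR)-6-(iodomethyl)-6-methyl-2,5-dioxooctahydro-1-benzofuran-3-yl]phosphonate
Product: 8 diethyl [(3aS,6R,7aR)-5-hydroxy-6-(iodomethyl)-6-methyl-2-oxo-5-[1-(trimethylsilyl)ethenyl]octahydro-1-benzofuran-3-yl]phosphonate (mixture of epimers at C5 and at the phosphonate carbon)
Conditions: CH2=C(SiMe3)MgBr (3 equiv, from CH2=C(Br)SiMe3 and Mg), THF, −78 → 0 °C; aq. NH4Cl
Reagents that add atoms: [1-(trimethylsilyl)ethenyl]magnesium bromide, C=C([Mg]Br)[Si](C)(C)C
Why: Grignard 1,2-addition to the C5 ketone after the first equivalent has turned the acidic phosphonoacetate into its enolate, which shields the lactone carbonyl; the carbinol centre disappears in step 8, so its configuration does not matter.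

**Step 8**
Reactants: 8 diethyl [(3aS,6R,7aR)-5-hydroxy-6-(iodomethyl)-6-methyl-2-oxo-5-[1-(trimethylsilyl)ethenyl]octahydro-1-benzofuran-3-yl]phosphonate
Product: 10 diethyl [(3aS,6R,7aR)-5-ethenylidene-6-(iodomethyl)-6-methyl-2-oxooctahydro-1-benzofuran-3-yl]phosphonate, via tertiary trifluoroacetate 9 (not isolated)
Conditions: (CF3CO)2O, pyridine, CH2Cl2, 0 °C; then Bu4NF, THF, 0 °C → rt
Reagents that add atoms: none
Why: Peterson-type β-elimination of a β-silyl allylic ester, in which fluoride attack on silicon expels the tertiary trifluoroacetate across C4–C5 and should give the exocyclic allene C5=C4=C15H2.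

**Step 9**
Reactants: 10 diethyl [(3aS,6R,7aR)-5-ethenylidene-6-(iodomethyl)-6-methyl-2-oxooctahydro-1-benzofuran-3-yl]phosphonate
Product: 13 methyl 2-[(1S,2R,4R)-2-acetoxy-5-ethenylidene-4-(iodomethyl)-4-methylcyclohexyl]-2-(diethoxyphosphoryl)acetate, via lithium carboxylate 11 (not isolated), via hydroxy methyl ester 12 (not isolated)
Conditions: LiOH (1.05 equiv), THF/H2O, 0 °C → rt; evaporate; MeI, DMF, rt; then Ac2O, pyridine, DMAP, 0 °C → rt
Reagents that add atoms: lithium hydroxide, [Li+].[OH-]; iodomethane, CI; acetic anhydride, CC(=O)OC(C)=O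
Why: Saponification of the lactone, O-methylation of the carboxylate and acetylation of the freed C8 hydroxyl in one flask, so that the γ-hydroxy ester has no time to relactonise; no stereocentre is affected.

**Step 10**
Reactants: 14 2-methylpropanoic acid (isobutyric acid)
Product: 15 ethenyl 2-methylpropanoate (vinyl isobutyrate)
Conditions: vinyl acetate (excess), Pd(OAc)2 (2 mol %), KOH (10 mol %), 40 °C
Reagents that add atoms: vinyl acetate, C=COC(C)=O
Why: Palladium-catalysed transvinylation (vinyl exchange) from vinyl acetate to the carboxylic acid.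

**Step 11**
Reactants: 13 methyl 2-[(1S,2R,4R)-2-acetoxy-5-ethenylidene-4-(iodomethyl)-4-methylcyclohexyl]-2-(diethoxyphosphoryl)acetate; 15 ethenyl 2-methylpropanoate
Product: 16 methyl 2-[(2S,3R,4aR,7S)-3-acetoxy-4a,8-dimethyl-7-(2-methylpropanoyloxy)-1,2,3,4,4a,5,6,7-octahydronaphthalen-2-yl]-2-(diethoxyphosphoryl)acetate
Conditions: Bu3SnH (1.3 equiv) and AIBN (0.2 equiv) by syringe pump over 8 h, 15 (30 equiv), PhH (0.02 M in 13), 80 °C
Reagents that add atoms: none
Why: Proposed new method: Bu3Sn• abstracts iodine from C1; the neopentyl C1 radical, which has no productive ring closure of its own (attack on C5 would give a cyclopropane and a vinyl radical, attack on C4 a cyclobutane), adds to the CH2 terminus of 15 (C1–C2), and the resulting α-acyloxy C3 radical closes ring A on the central allene carbon C4 (C3–C4), leaving an allyl radical over C5–C4–C15 that takes hydrogen from Bu3SnH at the unhindered C15 terminus to give the C15 methyl and the C4=C5 olefin. The closest known reaction types are stannane-mediated radical addition–cyclisation (annulation) cascades of alkyl iodides with alkenes and ring closures of carbon radicals at the central carbon of allenes; their union as a two-bond annulation with a vinyl ester is the untested part, and it rests on the allyl-radical driving force and on the Thorpe–Ingold effect of quaternary C10. Ring A closes 6-exo-trig with respect to the C4=C15 π bond (6-endo with respect to C5=C4), the geometry in which C3 reaches the in-plane p orbital of C4 while C1 lies equatorial on ring B. The new stereocentre C3 is set in a chair-like transition state in which ring A grows trans-decalin-like under the axial C14 methyl and the isobutyrate sits pseudo-equatorial, which places it cis to C14 (3β). The step needs chemoselectivity (capture of the C1 radical by 15 before reduction, secured by excess 15 and slow stannane addition; ring closure before telomerisation, secured by the rigid 1,2-disposition of C1 and the allene on ring B), regioselectivity of closure (central C4 and not 5-exo at the fully substituted C5 next to C10) and of hydrogen delivery (C15 and not the tertiary C5), and an inert side chain, secured by carrying the acrylate as its phosphonate.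

**Step 12**
Reactants: 16 methyl 2-[(2S,3R,4aR,7S)-3-acetoxy-4a,8-dimethyl-7-(2-methylpropanoyloxy)-1,2,3,4,4a,5,6,7-octahydronaphthalen-2-yl]-2-(diethoxyphosphoryl)acetate
Product: 17 methyl 2-[(2R,3R,4aR,7S)-3-acetoxy-4a,8-dimethyl-7-(2-methylpropanoyloxy)-1,2,3,4,4a,5,6,7-octahydronaphthalen-2-yl]prop-2-enoate (target)
Conditions: (CH2O)n, LiCl, DBU, MeCN, rt
Reagents that add atoms: formaldehyde (from paraformaldehyde), C=O
Why: Horner–Wadsworth–Emmons olefination of the α-substituted phosphonoacetate with formaldehyde under Masamune–Roush conditions, mild enough for the acetate and the isobutyrate, should unveil the C11=C13 methylene without touching a stereocentre.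

**Compound list**

1 | (R)-4-(tert-butyldimethylsilyloxy)cyclohex-2-en-1-one | O=C1C=C[C@H](O[Si](C)(C)C(C)(C)C)CC1 | starting material
2 | (4R,6R)-4-(tert-butyldimethylsilyloxy)-6-methylcyclohex-2-en-1-one | O=C1C=C[C@H](O[Si](C)(C)C(C)(C)C)C[C@H]1C | intermediate
3 | (4R,6S)-4-(tert-butyldimethylsilyloxy)-6-(hydroxymethyl)-6-methylcyclohex-2-en-1-one | O=C1C=C[C@H](O[Si](C)(C)C(C)(C)C)C[C@@]1(C)CO | intermediate
4 | (4R,6R)-4-(tert-butyldimethylsilyloxy)-6-(iodomethyl)-6-methylcyclohex-2-en-1-one | O=C1C=C[C@H](O[Si](C)(C)C(C)(C)C)C[C@@]1(C)CI | intermediate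
5 | (4R,6R)-4-hydroxy-6-(iodomethyl)-6-methylcyclohex-2-en-1-one | O=C1C=C[C@H](O)C[C@@]1(C)CI | intermediate
6 | (1R,5R)-5-(iodomethyl)-5-methyl-4-oxocyclohex-2-en-1-yl (diethoxyphosphoryl)acetate | O=C1C=C[C@H](OC(=O)CP(=O)(OCC)OCC)C[C@@]1(C)CI | intermediate
7 | diethyl [(3aS,6R,7aR)-6-(iodomethyl)-6-methyl-2,5-dioxooctahydro-1-benzofuran-3-yl]phosphonate (C3 epimers) | CCOP(=O)(OCC)C1C(=O)O[C@@H]2C[C@@](C)(CI)C(=O)C[C@H]12 | intermediate
8 | diethyl [(3aS,6R,7aR)-5-hydroxy-6-(iodomethyl)-6-methyl-2-oxo-5-[1-(trimethylsilyl)ethenyl]octahydro-1-benzofuran-3-yl]phosphonate (C3 and C5 epimers) | CCOP(=O)(OCC)C1C(=O)O[C@@H]2C[C@@](C)(CI)C(O)(C(=C)[Si](C)(C)C)C[C@H]12 | intermediate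
9 | trifluoroacetate of 8 at the C5 hydroxyl | CCOP(=O)(OCC)C1C(=O)O[C@@H]2C[C@@](C)(CI)C(OC(=O)C(F)(F)F)(C(=C)[Si](C)(C)C)C[C@H]12 | intermediate
10 | diethyl [(3aS,6R,7aR)-5-ethenylidene-6-(iodomethyl)-6-methyl-2-oxooctahydro-1-benzofuran-3-yl]phosphonate (C3 epimers) | CCOP(=O)(OCC)C1C(=O)O[C@@H]2C[C@@](C)(CI)C(=C=C)C[C@H]12 | intermediate
11 | lithium 2-(diethoxyphosphoryl)-2-[(1S,2R,4R)-5-ethenylidene-2-hydroxy-4-(iodomethyl)-4-methylcyclohexyl]acetate | [Li+].[O-]C(=O)C(P(=O)(OCC)OCC)[C@H]1CC(=C=C)[C@](C)(CI)C[C@H]1O | intermediate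
12 | methyl 2-(diethoxyphosphoryl)-2-[(1S,2R,4R)-5-ethenylidene-2-hydroxy-4-(iodomethyl)-4-methylcyclohexyl]acetate | COC(=O)C(P(=O)(OCC)OCC)[C@H]1CC(=C=C)[C@](C)(CI)C[C@H]1O | intermediate
13 | methyl 2-[(1S,2R,4R)-2-acetoxy-5-ethenylidene-4-(iodomethyl)-4-methylcyclohexyl]-2-(diethoxyphosphoryl)acetate | COC(=O)C(P(=O)(OCC)OCC)[C@H]1CC(=C=C)[C@](C)(CI)C[C@H]1OC(C)=O | intermediate
14 | 2-methylpropanoic acid (isobutyric acid) | CC(C)C(=O)O | starting material
15 | ethenyl 2-methylpropanoate (vinyl isobutyrate) | C=COC(=O)C(C)C | intermediate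
16 | methyl 2-[(2S,3R,4aR,7S)-3-acetoxy-4a,8-dimethyl-7-(2-methylpropanoyloxy)-1,2,3,4,4a,5,6,7-octahydronaphthalen-2-yl]-2-(diethoxyphosphoryl)acetate | COC(=O)C(P(=O)(OCC)OCC)[C@H]1CC2=C(C)[C@@H](OC(=O)C(C)C)CC[C@]2(C)C[C@H]1OC(C)=O | intermediate
17 | methyl 2-[(2R,3R,4aR,7S)-3-acetoxy-4a,8-dimethyl-7-(2-methylpropanoyloxy)-1,2,3,4,4a,5,6,7-octahydronaphthalen-2-yl]prop-2-enoate | C=C(C(=O)OC)[C@H]1CC2=C(C)[C@@H](OC(=O)C(C)C)CC[C@]2(C)C[C@H]1OC(C)=O | target

**Step count and risks**

Total step count: 12. Longest linear sequence: 11 steps (steps 1–9, 11 and 12).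

Steps most likely to fail:

1. Step 11 (Proposed new method). The process at risk is premature reduction of the C1 radical, telomerisation of the vinyl ester before ring closure, or poor facial selectivity at C3. The fallback uses known chemistry, sets out from 13 and comes back at 16. Nickel-catalysed reductive cross-electrophile coupling of iodide 13 with (Z)-1-bromo-2-ethoxyethene (NiBr2·glyme, 4,4'-di-tert-butyl-2,2'-bipyridine, Mn, DMA) should make the C1–C2 bond and give the (Z)-enol ether F1. Mild aqueous acid (PPTS, acetone/H2O) should free the aldehyde F2. Nickel-catalysed reductive allene–aldehyde cyclisation (Ni(cod)2, 1,3-bis(2,6-diisopropylphenyl)imidazol-2-ylidene, Et3SiH, THF) should make the C3–C4 bond at the central allene carbon and give the triethylsilyl ether F3. HF·pyridine should give the allylic alcohol F4 as C3 epimers, Dess–Martin oxidation the enone F5, and Luche reduction (NaBH4, CeCl3·7H2O, MeOH, −78 °C) the 3β-alcohol F6. Isobutyryl chloride, pyridine and DMAP then give 16.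

2. Step 7. The process at risk is enolisation of the hindered C5 ketone by the bulky α-silylvinyl nucleophile, or fragmentation of the γ-iodo alkoxide. The fallback sets out from 7 and comes back at 10. The smaller ethynylmagnesium bromide (3 equiv, THF, −78 → 0 °C) should give the tertiary propargylic alcohol F7, and acetylation (Ac2O, DMAP, Et3N) the propargylic acetate F8. SN2' hydride delivery with [(Ph3P)CuH]6 (PhH, rt) should then give allene 10.

3. Step 3. The process at risk is slow displacement at the neopentyl carbon with competing retro-aldol cleavage of the β-hydroxy ketone; upstream, step 2 could also lose formaldehyde or show poor facial selectivity. The fallback sets out from 2, never passes through a neopentyl alcohol, and comes back at 4. LiN(iPr)2/Me3SiCl should convert 2 into the 2-silyloxy diene F9. Furukawa cyclopropanation (Et2Zn, CH2I2, CH2Cl2, 0 °C) of the electron-rich enol ether double bond, anti to the C8 silyloxy group, should give the siloxycyclopropane F10. N-Iodosuccinimide (CH2Cl2, 0 °C) should open the CH2–C(OSi) bond to give the β-iodo ketone 4 directly.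

**Further compounds**

F1 | step 11 | (Z)-enol ether: 13 with CH2I replaced by CH2CH=CHOEt | COC(=O)C(P(=O)(OCC)OCC)[C@H]1CC(=C=C)[C@](C)(C/C=C\OCC)C[C@H]1OC(C)=O
F2 | step 11 | aldehyde: 13 with CH2I replaced by CH2CH2CHO | COC(=O)C(P(=O)(OCC)OCC)[C@H]1CC(=C=C)[C@](C)(CCC=O)C[C@H]1OC(C)=O
F3 | step 11 | triethylsilyl ether of the cyclised allylic alcohol (C3 epimers) | COC(=O)C(P(=O)(OCC)OCC)[C@H]1CC2=C(C)C(O[Si](CC)(CC)CC)CC[C@]2(C)C[C@H]1OC(C)=O
F4 | step 11 | cyclised allylic alcohol (C3 epimers): 16 with OH in place of the isobutyrate | COC(=O)C(P(=O)(OCC)OCC)[C@H]1CC2=C(C)C(O)CC[C@]2(C)C[C@H]1OC(C)=O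
F5 | step 11 | 3-oxo-4-ene enone corresponding to 16 | COC(=O)C(P(=O)(OCC)OCC)[C@H]1CC2=C(C)C(=O)CC[C@]2(C)C[C@H]1OC(C)=O
F6 | step 11 | 3β-alcohol: 16 with OH in place of the isobutyrate | COC(=O)C(P(=O)(OCC)OCC)[C@H]1CC2=C(C)[C@@H](O)CC[C@]2(C)C[C@H]1OC(C)=O
F7 | step 7 | tertiary propargylic alcohol: 7 with C5(OH)(C≡CH) in place of the ketone (C5 epimers) | CCOP(=O)(OCC)C1C(=O)O[C@@H]2C[C@@](C)(CI)C(O)(C#C)C[C@H]12
F8 | step 7 | propargylic acetate of F7 | CCOP(=O)(OCC)C1C(=O)O[C@@H]2C[C@@](C)(CI)C(OC(C)=O)(C#C)C[C@H]12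
F9 | step 3 | (R)-5-(tert-butyldimethylsilyloxy)-1-methyl-2-(trimethylsilyloxy)cyclohexa-1,3-diene | C[Si](C)(C)OC1=C(C)C[C@@H](O[Si](C)(C)C(C)(C)C)C=C1
F10 | step 3 | siloxycyclopropane: 4-(tert-butyldimethylsilyloxy)-6-methyl-1-(trimethylsilyloxy)bicyclo[4.1.0]hept-2-ene, CH2 bridge trans to the C4 silyloxy group | C[Si](C)(C)O[C@]12C=C[C@H](O[Si](C)(C)C(C)(C)C)C[C@@]1(C)C2
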